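**Retrosynthetic overview**
- The free acid is released last from its sodium salt. Before that come hydrogenolysis of four benzyl ethers, sulfation of the single free 4'-hydroxyl, and removal of the 4'-O-allyl group that marks this position.
- The C5 and C7 benzyloxy groups go back to C–F bonds (double SNAr with benzyloxide on a 5,7-difluoro-3-benzyloxyflavone).
- Ring C is cut at C3–C4 and O1–C8a: the enolate of a B-ring α-benzyloxy ketone is aroylated by 2,4,6-trifluorobenzoyl chloride, and the diketonate oxygen then displaces an ortho fluoride.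
- Feature used: in ring A the oxygen-bearing carbons C8a (O1), C5 and C7 are ortho, ortho and para to C4a, which carries the C4 carbonyl, so every ring A C–O bond sits where a carbonyl-activated aryl fluoride undergoes SNAr.
- The B-ring ketone comes from an aryl Grignard reagent and a Weinreb amide. Rings A and B are bought as benzenes; ring C is the only ring formed (step 5).

Key step: step 5

Assumption: the target is taken as the free hydrogen sulfate as drawn (no stereocentres); aryl hydrogen sulfates are acid-labile, so the sodium salt is carried to the end and the acid is set free cold in the last step.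

**Step 1**
Reactants: 1 2-(benzyloxy)phenol
Product: 2 2-(benzyloxy)-4-bromophenol
Conditions: NBS (1.0 equiv), MeCN, 0 °C to rt, dark
Reagents that add atoms: N-bromosuccinimide, O=C1CCC(=O)N1Br
Why: Electrophilic aromatic bromination in a polar solvent should go para to the free hydroxyl, the stronger director, as it does for guaiacol-type phenols.

**Step 2**
Reactants: 2 2-(benzyloxy)-4-bromophenol; 3 allyl bromide
Product: 4 1-(allyloxy)-2-(benzyloxy)-4-bromobenzene
Conditions: K2CO3, DMF, rt
Reagents that add atoms: none
Why: Williamson etherification of the phenoxide with a reactive allylic bromide should be clean and leaves the aryl bromide untouched.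

**Step 3**
Reactants: 5 2-(benzyloxy)acetyl chloride; 6 N,O-dimethylhydroxylamine hydrochloride
Product: 7 2-(benzyloxy)-N-methoxy-N-methylacetamide
Conditions: Et3N (2.2 equiv), CH2Cl2, 0 °C to rt
Reagents that add atoms: none
Why: N-acylation of the hydroxylamine by an acid chloride is the standard Weinreb amide formation.

**Step 4**
Reactants: 4 1-(allyloxy)-2-(benzyloxy)-4-bromobenzene; 7 2-(benzyloxy)-N-methoxy-N-methylacetamide
Product: 9 1-[4-(allyloxy)-3-(benzyloxy)phenyl]-2-(benzyloxy)ethan-1-one, via aryl Grignard reagent 8 (not isolated)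
Conditions: Mg turnings, I2 (cat.), THF, 45 °C; then 7, THF, 0 °C to rt; 1 M HCl, 0 °C
Reagents that add atoms: magnesium, [Mg] (kept only in intermediate 8)
Why: In this Weinreb ketone synthesis the aryl Grignard reagent adds once to the amide, and the magnesium chelate of the tetrahedral adduct should hold until the acidic quench, so no tertiary alcohol forms.

**Step 5**
Reactants: 9 1-[4-(allyloxy)-3-(benzyloxy)phenyl]-2-(benzyloxy)ethan-1-one; 10 2,4,6-trifluorobenzoyl chloride
Product: 12 2-[4-(allyloxy)-3-(benzyloxy)phenyl]-3-(benzyloxy)-5,7-difluoro-4H-chromen-4-one, via trifluorobenzoyl diketone 11 (not isolated)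
Conditions: LiN(SiMe3)2 (2.1 equiv), THF, −78 °C; 10 (1.05 equiv), −78 to 0 °C; then DMF, 60 °C; aq. NH4Cl
Reagents that add atoms: none
Why: LiN(SiMe3)2 converts 9 into its lithium Z-enolate, held as a five-membered chelate by the α-benzyloxy oxygen, and this attacks the acid chloride at carbon (Claisen-type C-aroylation, C3–C4) to give diketone 11, which the second equivalent of base deprotonates at once. On warming with DMF the diketonate oxygen on the B-ring carbonyl should add to an ortho C–F carbon of the trifluorophenyl ring, giving a Meisenheimer adduct stabilised by the ortho acyl group and the two other fluorines, and loss of fluoride forms O1–C8a. The closest known reaction type is the one-pot aroylation and SNAr cyclisation of ketone enolates or enamines with 2-fluorobenzoyl chlorides, which delivers chromones, flavones and 4-quinolones. Ring C closes in a 6-exo-trig addition–elimination, and no stereocentre is formed because C3 ends as an sp2 carbon. The step needs C- over O-acylation, which the tight lithium chelate in THF at low temperature should secure (an enol ester from O-acylation would be expected to pass its acyl group on to remaining enolate, giving the more stable diketonate), and it needs closure at an ortho fluorine, which geometry secures: the two ortho fluorines are equivalent, the para fluorine is out of reach, and the other diketonate oxygen has no leaving group within reach.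

**Step 6**
Reactants: 12 2-[4-(allyloxy)-3-(benzyloxy)phenyl]-3-(benzyloxy)-5,7-difluoro-4H-chromen-4-one
Product: 14 2-[4-(allyloxy)-3-(benzyloxy)phenyl]-3,5,7-tris(benzyloxy)-4H-chromen-4-one, via 7-benzyloxy-5-fluoro monoether 13 (not isolated)
Conditions: BnOH (2.5 equiv), NaH (2.4 equiv), THF, 0 °C; then 12, DMF, 0 to 50 °C
Reagents that add atoms: benzyl alcohol, OCc1ccccc1 (two equivalents, delivered as sodium benzyloxide, [Na+].[O-]Cc1ccccc1)
Why: Both fluorides are activated for SNAr by the pyranone carbonyl (C7 para, C5 ortho), so benzyloxide should displace the less hindered C7–F first and then C5–F, the order being immaterial because both are replaced.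

**Step 7**
Reactants: 14 2-[4-(allyloxy)-3-(benzyloxy)phenyl]-3,5,7-tris(benzyloxy)-4H-chromen-4-one
Product: 15 3,5,7-tris(benzyloxy)-2-[3-(benzyloxy)-4-hydroxyphenyl]-4H-chromen-4-one
Conditions: Pd(PPh3)4 (cat.), morpholine, THF, rt
Reagents that add atoms: none
Why: In this Tsuji–Trost deallylation zerovalent palladium ionises the aryl allyl ether to a π-allyl complex that morpholine traps, so only the 4'-oxygen is unmasked and the benzyl ethers stay.

**Step 8**
Reactants: 15 3,5,7-tris(benzyloxy)-2-[3-(benzyloxy)-4-hydroxyphenyl]-4H-chromen-4-one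
Product: 17 sodium 2-(benzyloxy)-4-[3,5,7-tris(benzyloxy)-4-oxo-4H-chromen-2-yl]phenyl sulfate, via pyridinium aryl sulfate 16 (not isolated)
Conditions: SO3·pyridine (4 equiv), pyridine, 50 °C; then aq. NaHCO3, 0 °C
Reagents that add atoms: sulfur trioxide–pyridine complex, [O-]S(=O)(=O)[n+]1ccccc1; sodium hydrogen carbonate, [Na+].OC([O-])=O
Why: O-sulfation of a phenol with sulfur trioxide–pyridine is standard, and the 4'-hydroxyl is the only free hydroxyl, so the sulfate can enter nowhere else.

**Step 9**
Reactants: 17 sodium 2-(benzyloxy)-4-[3,5,7-tris(benzyloxy)-4-oxo-4H-chromen-2-yl]phenyl sulfate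
Product: 18 sodium 2-hydroxy-4-(3,5,7-trihydroxy-4-oxo-4H-chromen-2-yl)phenyl sulfate
Conditions: H2 (1 atm), 10% Pd/C, THF/MeOH/H2O, rt
Reagents that add atoms: none
Why: Catalytic hydrogenolysis should cleave all four benzyl ethers under neutral conditions that leave the aryl sulfate salt and the flavonol C2=C3 bond intact.

**Step 10**
Reactants: 18 sodium 2-hydroxy-4-(3,5,7-trihydroxy-4-oxo-4H-chromen-2-yl)phenyl sulfate
Product: 19 2-hydroxy-4-(3,5,7-trihydroxy-4-oxo-4H-chromen-2-yl)phenyl hydrogen sulfate (quercetin 4'-O-sulfate, CNP0211268.0)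
Conditions: 1.0 M HCl (1.0 equiv), H2O/MeOH, 0 °C; C18 cartridge (H2O wash, MeOH elution); freeze-drying
Reagents that add atoms: none
Why: Simple protonation of the sulfate salt with one equivalent of mineral acid, kept cold and followed at once by reversed-phase desalting, should limit acid-catalysed loss of the sulfate.

**Compound list**
1 | 2-(benzyloxy)phenol | Oc1ccccc1OCc1ccccc1 | starting material
2 | 2-(benzyloxy)-4-bromophenol | Oc1ccc(Br)cc1OCc1ccccc1 | intermediate
3 | allyl bromide | C=CCBr | starting material
4 | 1-(allyloxy)-2-(benzyloxy)-4-bromobenzene | C=CCOc1ccc(Br)cc1OCc1ccccc1 | intermediate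
5 | 2-(benzyloxy)acetyl chloride | O=C(Cl)COCc1ccccc1 | starting material
6 | N,O-dimethylhydroxylamine hydrochloride | CNOC.Cl | starting material
7 | 2-(benzyloxy)-N-methoxy-N-methylacetamide | CON(C)C(=O)COCc1ccccc1 | intermediate
8 | [4-(allyloxy)-3-(benzyloxy)phenyl]magnesium bromide | C=CCOc1ccc([Mg]Br)cc1OCc1ccccc1 | intermediate (not isolated)
9 | 1-[4-(allyloxy)-3-(benzyloxy)phenyl]-2-(benzyloxy)ethan-1-one | O=C(COCc1ccccc1)c1ccc(OCC=C)c(OCc2ccccc2)c1 | intermediate
10 | 2,4,6-trifluorobenzoyl chloride | O=C(Cl)c1c(F)cc(F)cc1F | starting material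
11 | 1-[4-(allyloxy)-3-(benzyloxy)phenyl]-2-(benzyloxy)-3-(2,4,6-trifluorophenyl)propane-1,3-dione (present as its lithium enolate) | O=C(c1ccc(OCC=C)c(OCc2ccccc2)c1)C(OCc1ccccc1)C(=O)c1c(F)cc(F)cc1F | intermediate (not isolated)
12 | 2-[4-(allyloxy)-3-(benzyloxy)phenyl]-3-(benzyloxy)-5,7-difluoro-4H-chromen-4-one | O=c1c(OCc2ccccc2)c(-c2ccc(OCC=C)c(OCc3ccccc3)c2)oc2cc(F)cc(F)c12 | intermediate
13 | 2-[4-(allyloxy)-3-(benzyloxy)phenyl]-3,7-bis(benzyloxy)-5-fluoro-4H-chromen-4-one | O=c1c(OCc2ccccc2)c(-c2ccc(OCC=C)c(OCc3ccccc3)c2)oc2cc(OCc3ccccc3)cc(F)c12 | intermediate (not isolated)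
14 | 2-[4-(allyloxy)-3-(benzyloxy)phenyl]-3,5,7-tris(benzyloxy)-4H-chromen-4-one | O=c1c(OCc2ccccc2)c(-c2ccc(OCC=C)c(OCc3ccccc3)c2)oc2cc(OCc3ccccc3)cc(OCc3ccccc3)c12 | intermediate
15 | 3,5,7-tris(benzyloxy)-2-[3-(benzyloxy)-4-hydroxyphenyl]-4H-chromen-4-one | O=c1c(OCc2ccccc2)c(-c2ccc(O)c(OCc3ccccc3)c2)oc2cc(OCc3ccccc3)cc(OCc3ccccc3)c12 | intermediate
16 | pyridinium 2-(benzyloxy)-4-[3,5,7-tris(benzyloxy)-4-oxo-4H-chromen-2-yl]phenyl sulfate | O=c1c(OCc2ccccc2)c(-c2ccc(OS(=O)(=O)[O-])c(OCc3ccccc3)c2)oc2cc(OCc3ccccc3)cc(OCc3ccccc3)c12.c1cc[nH+]cc1 | intermediate (not isolated)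
17 | sodium 2-(benzyloxy)-4-[3,5,7-tris(benzyloxy)-4-oxo-4H-chromen-2-yl]phenyl sulfate | O=c1c(OCc2ccccc2)c(-c2ccc(OS(=O)(=O)[O-])c(OCc3ccccc3)c2)oc2cc(OCc3ccccc3)cc(OCc3ccccc3)c12.[Na+] | intermediate
18 | sodium 2-hydroxy-4-(3,5,7-trihydroxy-4-oxo-4H-chromen-2-yl)phenyl sulfate | O=c1c(O)c(-c2ccc(OS(=O)(=O)[O-])c(O)c2)oc2cc(O)cc(O)c12.[Na+] | intermediate
19 | 2-hydroxy-4-(3,5,7-trihydroxy-4-oxo-4H-chromen-2-yl)phenyl hydrogen sulfate | O=c1c(O)c(-c2ccc(OS(=O)(=O)O)c(O)c2)oc2cc(O)cc(O)c12 | target

**Step count**
Total: 10 steps. Longest linear sequence: 9 steps (1, 2, 4, 5, 6, 7, 8, 9, 10); step 3 is the one-step side branch.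

**Steps most likely to fail**

Step 5. The enolate may be acylated at oxygen, proton transfer from the more acidic diketone may quench enolate before it is acylated, or an enolate may attack the para C–F of another molecule before ring C closes, so that one flask does not deliver both bonds. The fallback sets out from 9 and comes back at 12. The lithium enolate of 9 (LiN(SiMe3)2, THF, −78 °C) is added to 2,4,6-trifluorobenzaldehyde, which can react only at carbon, to give the aldol 1-[4-(allyloxy)-3-(benzyloxy)phenyl]-2-(benzyloxy)-3-hydroxy-3-(2,4,6-trifluorophenyl)propan-1-one F1 as a mixture of diastereomers, both of which lead on. Dess–Martin periodinane in CH2Cl2 oxidises F1 to diketone 11, which is now isolated, and K2CO3 in DMF at 25 to 60 °C closes ring C by the same intramolecular SNAr to give 12.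

Step 6. The second fluoride, deactivated by the first benzyloxy group, may be displaced slowly, and at the temperature then needed benzyloxide may add to C2 of the pyranone and open ring C or isomerise the allyl ether. The fallback sets out from 13 (made on purpose with one equivalent of sodium benzyloxide at 0 °C) and comes back at 14. Treating 13 with 2-(methylsulfonyl)ethanol and NaH in DMF at 0 °C to rt should give the SNAr ether 2-[4-(allyloxy)-3-(benzyloxy)phenyl]-3,7-bis(benzyloxy)-5-[2-(methylsulfonyl)ethoxy]-4H-chromen-4-one F2, which is not isolated. It loses methyl vinyl sulfone by β-elimination to give 2-[4-(allyloxy)-3-(benzyloxy)phenyl]-3,7-bis(benzyloxy)-5-hydroxy-4H-chromen-4-one F3. The elimination makes the displacement irreversible, and the chelated 5-phenoxide protects the pyranone from further alkoxide attack. Benzyl bromide and K2CO3 in DMF at 60 °C then benzylate F3 to 14.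

Step 10. Acid-catalysed cleavage of the S–O bond may strip the sulfate while the free acid is desalted and concentrated, and salt removal may be incomplete. The fallback sets out from 17 and comes back at 19, replacing steps 9 and 10. While the molecule is still lipophilic, 17 is partitioned between ethyl acetate and ice-cold 1 M HCl, so that the salt leaves in the water layer and the organic layer holds 2-(benzyloxy)-4-[3,5,7-tris(benzyloxy)-4-oxo-4H-chromen-2-yl]phenyl hydrogen sulfate F4. Hydrogenolysis of F4 (H2, 10% Pd/C, THF/H2O, rt) should then give 19 directly, with toluene as the only co-product, so that filtration and cold evaporation replace desalting.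

**Further compounds**
F1 | step 5 | 1-[4-(allyloxy)-3-(benzyloxy)phenyl]-2-(benzyloxy)-3-hydroxy-3-(2,4,6-trifluorophenyl)propan-1-one (mixture of diastereomers) | O=C(c1ccc(OCC=C)c(OCc2ccccc2)c1)C(OCc1ccccc1)C(O)c1c(F)cc(F)cc1F
F2 | step 6 | 2-[4-(allyloxy)-3-(benzyloxy)phenyl]-3,7-bis(benzyloxy)-5-[2-(methylsulfonyl)ethoxy]-4H-chromen-4-one | O=c1c(OCc2ccccc2)c(-c2ccc(OCC=C)c(OCc3ccccc3)c2)oc2cc(OCc3ccccc3)cc(OCCS(C)(=O)=O)c12
F3 | step 6 | 2-[4-(allyloxy)-3-(benzyloxy)phenyl]-3,7-bis(benzyloxy)-5-hydroxy-4H-chromen-4-one | O=c1c(OCc2ccccc2)c(-c2ccc(OCC=C)c(OCc3ccccc3)c2)oc2cc(OCc3ccccc3)cc(O)c12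
F4 | step 10 | 2-(benzyloxy)-4-[3,5,7-tris(benzyloxy)-4-oxo-4H-chromen-2-yl]phenyl hydrogen sulfate | O=c1c(OCc2ccccc2)c(-c2ccc(OS(=O)(=O)O)c(OCc3ccccc3)c2)oc2cc(OCc3ccccc3)cc(OCc3ccccc3)c12
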